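A flask whose right-handed substrate stayed right-handed could not have turned more than half of its charge into left-handed product, yet the dawn run reached 75.4 % at 6.00 h. So exchange was at work, and I asked the question the other way round: how slow would the crossing have to be to hold the flask back?

| flask | left-handed substrate | right-handed substrate | gas | free catalyst | racemization catalyst | added ligand | remark | time |
|---|---|---|---|---|---|---|---|---|
| dawn | 1 M | 1 M | 150 mM (held) | 0.5 mol% | 0.2 mol% | 8 mM | run made earlier |  |
| autumn | 2 M | 2 M | 150 mM (held) | 0.5 mol% | 0.4 mol% | 8 mM | run made earlier |  |
| flask | 2.0 M | 2.0 M | 150 mM (held) | 0.5 mol% | 0.2 mol% | 8.0 mM |  | 6.0 h |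

| run | time / h | left-handed product / % | right-handed product / % |
|---|---|---|---|
| dawn | 0.500 | 11.2 | 0 |
| dawn | 1.00 | 21.3 | 0.3 |
| dawn | 2.50 | 44.7 | 0.9 |
| dawn | 6.00 | 75.4 | 0.9 |
| autumn | 1.50 | 59.6 | 0.5 |
| autumn | 3.00 | 87.4 | 0.4 |
| autumn | 5.00 | 96.4 | 0.5 |
| autumn | 6.00 | 97.5 | 1.8 |

(standard deviation of a reading: 0.5 percentage points)

- free catalyst is single-handed; left-handed substrate and right-handed substrate are mirror images of each other, charged as a racemate, each of them at the stated concentration
- at the start none of the gas is in solution
- an excess is the difference of the two amounts in percent of their sum
- an excess is below zero if the other one leads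

- left-handed product and right-handed product together, in percent of the left-handed substrate and right-handed substrate charged together, at 6.0 h
- excess of left-handed product over right-handed product in the product at 6.0 h
- whether the exchange between left-handed substrate and right-handed substrate keeps pace with the reaction: how far the product's excess at 6.0 h gets from its value without exchange to its value with instant exchange (above 80 % keeps pace, below 20 % hardly takes part, else lags behind)

Right-handed product stood at 0.9 % at 6.00 h in the dawn run against 75.4 % left-handed product, so nearly all of the substrate that reacted went through the left-handed form, and right-handed substrate drained no faster than it crossed. The dawn run's pseudo-first-order loss constant for total substrate, 0.240 h⁻¹, stood close to the 0.238 h⁻¹ of its first reading, so no early burst showed, and I took it as a floor for its exchange constant. Taking exchange as proportional to c(racemization catalyst), from 2.00 mM in the dawn run to 4.00 mM in the flask, I got at most 2.08 h for the flask's exchange time, the mean wait of a substrate molecule before it crosses. My ceiling for that wait lay below the flask's 6.0 h.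

For two first-order pools in series, the drain time, one over the loss constant, stays below reaction time plus exchange time. The autumn run had the flask's substrate, free catalyst and ligand, and its loss constant of 0.701 h⁻¹ gave a drain time of 1.43 h. With 8.00 mM of racemization catalyst, its exchange time was half the flask's, so I estimated that the flask added up to 1.04 h. That estimate put the flask's yield between 91.2 % and 98.5 %, so I committed to keeping pace.

The forecast gave 98 % yield, 98 % excess and keeps pace: “exchange should stay well ahead”. The flask gave 98.3 %, 97.4 % and keeps pace, 95 % of the way.

    left-handed substrate + racemization catalyst ⇌ right-handed substrate + racemization catalyst, rate k1*[racemization catalyst]*[left-handed substrate] forward; the back reaction follows from the equilibrium constant (k = 6.90 M⁻¹ min⁻¹)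
    partner + free catalyst + right-handed substrate → free catalyst + right-handed product (k = 0.510 M⁻² min⁻¹)
    free catalyst + added ligand ⇌ idle complex, settled at all times (K = 850 M⁻¹)
    partner + free catalyst + left-handed substrate → free catalyst + left-handed product (k = 58.0 M⁻² min⁻¹)
    gas ⇌ partner, rate k5*(csat - [partner]) (kL = 0.600 min⁻¹)

The flask's forward exchange half-life of 0.42 h makes its exchange time 0.604 h, below my ceiling of 2.08 h, and its yield gives a drain time of 1.47 h. The neighbouring flask has 0.05 mol% of racemization catalyst, a quarter of the flask's, so its exchange time is 2.42 h. Adding the difference gives that flask an estimated drain time of 3.28 h and an estimated lowest yield of 83.9 %. That neighbour gave 90.3 % yield and 95.0 % excess, with 8.02 % right-handed substrate against 1.64 % left-handed substrate remaining.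

The runs were computed with made-up constants.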